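Abbreviations used throughout: TBS = tert-butyldimethylsilyl (TBSO = its ether), TMS = trimethylsilyl, TMSE = 2-(trimethylsilyl)ethyl. Ring atoms carry isochromene numbers (C1, O2, C3, C4, C4a, C5–C8, C8a); the side chain is numbered C1′ (on C3) to C7′ (carboxyl carbon).

## The problem

The target is a 7,8-dihydro-6H-isochromen-6-one: a 4H-pyran (O2, C1, C3, C4, C4a, C8a) fused along C4a–C8a to a six-membered carbocycle (C4a, C5, C6, C7, C8, C8a). The pyran oxygen is conjugated through C3=C4 and C4a=C5 to the C6 ketone, so the bicycle is a push–pull 4-ylidene-4H-pyran that is electrophilic at C1.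

The carbocycle carries on consecutive atoms the C5 chlorine, the C6 ketone, a quaternary tertiary carbinol at C7 (S) and a secondary carbinol at C8 (R), with the two hydroxyls trans. C7 and C8 are neighbours and can be set together. No other ring atom needs control, because C4a and C8a are trigonal in the target.

The third stereocentre, C5′ (S), is separated from the ring by the (1′E,3′E)-diene and cannot be induced from it. It has to arrive in an enantiopure fragment.

Several groups will not survive rough treatment:
- The C8 hydroxyl is β to the C6 carbonyl, so its alkoxide can open C7–C8 by retro-aldol cleavage. It is also allylic to the C8a=C1 enol ether, so strong acid can ionise it.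
- C7–OH with C6=O is an α-ketol.
- C1 is attacked by amines.
- The diene and the free acid restrict oxidants and bases at the end.

Two features of the structure make a short route possible:
- The triad C6(=O)–C5(Cl)=C4a is exactly what opening of a 1-siloxy-2,2-dichlorocyclopropane leaves behind. The carbocycle can therefore come from a cyclopentanone by insertion of one chlorinated carbon, and C6, C7 and C8 then map onto prochiral 2-hydroxy-2-methylcyclopentane-1,3-dione.
- The quaternary C7 allows enolisation of C6 only toward C4a, and a methyl group on C3 is vinylogous to the C6 ketone, so the side chain can be attached by condensation.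

## Retrosynthesis

**Protecting groups.** Target 29 is traced to its bis-silyl ether 28 (two O–Si bonds) and this to the TMSE ester 27 (one ester C–O bond). Removing the ester first and the silyl ethers last, under acidic fluoride, means C8 never becomes an alkoxide next to the C6 ketone. A one-pot basic fluoride deprotection would risk exactly that. The forward steps must be a fluoride-triggered fragmentation of the β-silylethyl ester and an acidic desilylation.

**Side-chain attachment, C1′=C2′.** Ester 27 is cut at C1′=C2′ into the 3-methylpyran 16 and the enal 24. A cut at C3–C1′ would need a C3 oxygen function and a dienyl metal. Carrying the chain through the ring expansion would expose its trisubstituted alkene to the carbene. The chosen cut uses the acidity of the C3 methyl group. Compound 16 is the bare bicyclic core and 24 holds the only chain stereocentre. The forward reaction must attack through the terminal carbon of the extended enolate, dehydrate to the E alkene and leave C5′ alone.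

**Side chain.** Enal 24 is cut at C3′=C4′ to aldehyde 23 (Wittig). Aldehyde 23 comes from thioester 22, and 22 from imide 21. Imide 21 is cut at C5′–C6′ into the propionyl oxazolidinone 20 and the bromoacetate 19, itself made from 17 and 18. The two carbonyl termini are thus different from the outset (imide against ester). This avoids differentiating the two carboxyls of a methylsuccinic acid, which would give regioisomer mixtures. The auxiliary must set C5′.

**Pyran ring.** Pyran 16 is cut at O2–C3, through the exocyclic isomer 15, back to the aldehyde–alkyne 14. Aldehyde 14 is cut at the C1 carbonyl back to the vinyl compound 12. The neighbouring order, alkyne hydration before alkene cleavage, would put a π-acid on a 1,6-enyne; cleaving the alkene first removes that problem. Precursor 12 is a monocyclic cyclohexenone whose propargyl and vinyl groups are the latent C4–C3 and C1 atoms. The forward steps must cleave the vinyl group selectively and close the ring by 6-exo O-attack.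

**Key disconnection, C4a–C5 and C5–C6.** Chloroenone 12 is cut on both sides of C5, which removes the CCl carbon and leaves the cyclopentanone silyl enol ether 10. Chlorinating a preformed cyclohexenone would need electrophilic chlorine in the presence of an alkene and an alkyne. Building the six-membered ring directly would leave C7 and C8 to separate oxidations. The ring-expansion cut delivers ring size, unsaturation and chlorine in one step and moves the stereochemical problem onto a cyclopentane-1,3-dione. The forward reaction must add the carbene only to the enol ether and open cleanly.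

**Cyclopentanone substituents.** Enol ether 10 comes from ketone 9 (O–Si bond). Ketone 9 is cut at C8a–C(vinyl) and C4a–C4 into enone 6, a vinyl cuprate and propargyl bromide 7, through enolate 8. Stepwise alkylation of a saturated ketone could not place a carbon at C8a. The enolate must be alkylated before it is protonated; the configurations at C8a and C4a do not matter.

**Ring stereocentres.** Enone 6 comes from ketone 4 by dehydrogenation (through 5), 4 from diol 3 by silylation, 3 from dione 2 by desymmetrising reduction (C8–H bond), and 2 from 2-methylcyclopentane-1,3-dione 1 by hydroxylation (C7–O bond). Both ring stereocentres therefore rest on a single reduction of a prochiral dione.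

## Roads not taken

**Alternative 1:** The cut is C7–C8. The open-chain keto-aldehyde A1 is a 4-ylidene-4H-pyran that already carries the side chain, a formyl group on C8a and a C6/C7 1,2-dione. A chiral aminoindanol-derived triazolium carbene would convert the C8 aldehyde into an acyl-anion equivalent that adds to the C7 methyl ketone (intramolecular crossed benzoin reaction), closing the carbocycle and setting C7 in the hydroxy-dione A2.
- Merits: C7 is set by a catalyst, the skeleton is complete in one step, and the side chain is already in place.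
- Weak points: A2 has ketones at both C6 and C8 flanking C7. Only C8 may be reduced, and from the face that gives the trans-diol; both are vinylogous esters with nothing to tell them apart. The nucleophilic carbene can also add at C1 or into the polyene. The aldehyde is a deactivated vinylogous formate, and the acceptor carbonyl sits next to the more electrophilic C6 ketone. A1, with its exocyclic C4a=C5 geometry, is not simpler to make than the target.
- Comparison: this road is more convergent and does not depend on an enzyme screen. The chosen plan sets against that the fact that C7 and C8 are fixed together at the start and two ketones never have to be distinguished.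

**Alternative 2:** The cut runs through the pyran at C3–C4 and C1–O2. The enaminone A3 is a 2-chloro-3-methylcyclohexenone with the C7/C8 bis-silyl ether and a dimethylaminomethylene group at C8a, derived from a chiral-pool monoterpene ketone. It is deprotonated at the C4 methyl group; the dienolate is C-acylated by the dienoyl chloride A4, and the new enol oxygen displaces dimethylamine at C1. The product A5 is identical with 27.
- Merits: the pyran and the whole side chain arrive in one step, with no ozonolysis and no vinylogous aldol. Here it is better than the chosen plan, which needs steps 8, 9 and 15 to get from 12 to 27.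
- Weak points: the single stereocentre of the terpene lies at a carbon that ends trigonal, so C7 and C8 must be relayed from it by separate oxidations and the chlorine added in a further step. The key acylation must occur at the γ-carbon of a cross-conjugated dienolate with an acid chloride, where O-acylation and α-attack are the usual outcomes. A4 can also lose HCl to a vinylketene.
- Comparison: the chosen plan accepts a longer endgame. In return it gets the chlorine from the ring expansion itself, both ring stereocentres within two steps of an achiral dione, and bond formations of known type throughout.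

**Alternative 3:** The cut is C8–C8a. The aldehyde A6 is a 4-ylidene-4H-pyran with the side chain, an alkenyl triflate at C8a and a C6 ketone/C7 triethylsilyloxy/C8 aldehyde chain on C5. With CrCl2 and catalytic NiCl2 the alkenylchromium species adds to the aldehyde (Nozaki–Hiyama–Kishi reaction), closing the carbocycle and giving the C8 alcohol A7.
- Merits: the conditions are mild and selective for aldehydes over ketones and esters. The C8 hydroxyl is delivered free, so one silyl ether fewer has to be removed at the end, and only C7 must be made enantioselectively. In these respects it is better than the chosen plan.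
- Weak points: C8 depends on facial selectivity next to a carbon bearing silyloxy, methyl and acyl groups, where Felkin and chelation control point in opposite directions. A6 contains an α-quaternary β-keto aldehyde prone to deformylation. Its triflate requires a separately built pyran-3-one enol. Stoichiometric chromium is used on the most valuable intermediate.
- Comparison: the chosen plan closes the carbocycle early on a simple substrate and carries C8 as a silyl ether from step 2, at the cost of two deprotection steps.

Key step: step 7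

Remark on the chemistry: the target is read as (7S,8R) with trans hydroxyls and (S) at C5′. C8a and C4a in 8–14 are drawn as expected from anti addition, but both become trigonal in 16, so their control is not required.

## Route

Step 1
Reactants: 1 2-methylcyclopentane-1,3-dione
Product: 2 2-hydroxy-2-methylcyclopentane-1,3-dione
Conditions: dimethyldioxirane, acetone, 0 °C to rt
Reagents that add atoms: dimethyldioxirane, CC1(C)OO1
Why: Electrophilic oxygen transfer to the enol of the 2-substituted cyclic 1,3-dione (α-hydroxylation of a β-dicarbonyl) gives the tertiary alcohol; the product is still achiral.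

Step 2
Reactants: 2 2-hydroxy-2-methylcyclopentane-1,3-dione
Product: 3 (2S,3R)-2,3-dihydroxy-2-methylcyclopentan-1-one
Conditions: ketoreductase (selected from a panel), NADP+ (cat.), i-PrOH, phosphate buffer pH 7, 30 °C
Reagents that add atoms: none
Why: Enzymatic desymmetrising reduction of a prochiral 2,2-disubstituted cyclopentane-1,3-dione: the enzyme picks one enantiotopic carbonyl and one face, which sets C8 as R and thereby makes C7 the S stereocentre with the hydroxyls trans. Isopropanol recycles the cofactor.

Step 3
Reactants: 3 (2S,3R)-2,3-dihydroxy-2-methylcyclopentan-1-one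
Product: 4 (2S,3R)-2,3-bis(TBSO)-2-methylcyclopentan-1-one
Conditions: TBSOTf, 2,6-lutidine, CH2Cl2, −78 to 0 °C
Reagents that add atoms: tert-butyldimethylsilyl trifluoromethanesulfonate, CC(C)(C)[Si](C)(C)OS(=O)(=O)C(F)(F)F
Why: The silyl triflate silylates the secondary and the hindered tertiary α-ketol hydroxyl under a non-nucleophilic base; with C7 quaternary no β-elimination is possible.

Step 4
Reactants: 4 (2S,3R)-2,3-bis(TBSO)-2-methylcyclopentan-1-one
Product: 6 (4R,5S)-4,5-bis(TBSO)-5-methylcyclopent-2-en-1-one, via silyl enol ether 5 (not isolated)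
Conditions: LiN(iPr)2, Me3SiCl, THF, −78 °C; then Pd(OAc)2, MeCN, rt
Reagents that add atoms: none
Why: Saegusa–Ito oxidation: enolisation is possible only away from quaternary C7, and the silyl enol ether is dehydrogenated through an oxa-π-allylpalladium species and β-hydride elimination. C7 and C8 are untouched.

Step 5
Reactants: 6 (4R,5S)-4,5-bis(TBSO)-5-methylcyclopent-2-en-1-one; 7 propargyl bromide
Product: 9 (2S,3S,4R,5S)-4,5-bis(TBSO)-3-ethenyl-5-methyl-2-(prop-2-yn-1-yl)cyclopentan-1-one, via lithium enolate 8 (not isolated)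
Conditions: (CH2=CH)2CuLi (from CH2=CHLi and CuI), THF, −78 °C; then 7, HMPA, −78 to −20 °C
Reagents that add atoms: lithium divinylcuprate (CH2=CH)2CuLi, [Li+].C=C[Cu-]C=C
Why: Tandem conjugate addition–enolate alkylation: the cuprate adds to the 4-silyloxycyclopentenone anti to the C8 silyloxy group and the regiodefined enolate is C-alkylated anti to the new vinyl group. Quaternary C7 blocks enolate equilibration and the silyloxy β-elimination that usually troubles such enolates; both new centres later become trigonal.

Step 6
Reactants: 9 (2S,3S,4R,5S)-4,5-bis(TBSO)-3-ethenyl-5-methyl-2-(prop-2-yn-1-yl)cyclopentan-1-one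
Product: 10 (3S,4R,5S)-4,5-bis(TBSO)-3-ethenyl-5-methyl-2-(prop-2-yn-1-yl)-1-(trimethylsilyloxy)cyclopent-1-ene
Conditions: Me3SiOTf, Et3N, CH2Cl2, 0 °C
Reagents that add atoms: trimethylsilyl trifluoromethanesulfonate, C[Si](C)(C)OS(=O)(=O)C(F)(F)F
Why: Soft enolisation with silyl triflate and amine gives the only possible, tetrasubstituted C6=C4a silyl enol ether without deprotonating the terminal alkyne; the C4a stereocentre is erased.

Step 7
Reactants: 10 (3S,4R,5S)-4,5-bis(TBSO)-3-ethenyl-5-methyl-2-(prop-2-yn-1-yl)-1-(trimethylsilyloxy)cyclopent-1-ene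
Product: 12 (4S,5R,6S)-5,6-bis(TBSO)-2-chloro-4-ethenyl-6-methyl-3-(prop-2-yn-1-yl)cyclohex-2-en-1-one, via dichlorocyclopropane 11 (not isolated)
Conditions: Cl3CCO2Na, DME, 85 °C
Reagents that add atoms: sodium trichloroacetate Cl3CCO2Na (source of dichlorocarbene), [Na+].[O-]C(=O)C(Cl)(Cl)Cl
Why: Thermal decarboxylation of the trichloroacetate releases dichlorocarbene under neutral conditions, and the electrophilic singlet carbene adds in a concerted [2+1] fashion to the C6=C4a enol ether to give the 1-siloxy-6,6-dichlorobicyclo[3.1.0]hexane 11. Loss of the chloride syn to the five-membered ring is concerted with disrotatory electrocyclic opening of the C6–C4a fusion bond, assisted by the siloxy oxygen, and the resulting 2-chloro-oxyallyl cation gives up its silyl group to chloride, leaving the C6 ketone with C5(Cl)=C4a. The closest known reaction type is the one-carbon ring expansion of cyclic trimethylsilyl enol ethers to 2-chlorocycloalk-2-enones through their dihalocarbene adducts. The six-membered carbocycle is not closed by a cyclisation mode; it arises from the five-membered ring by strain-driven expansion, with C5 inserted between C6 and C4a (bonds C4a–C5 and C5–C6). No new stereocentre remains, since the two bridgehead centres of 11 are destroyed on opening and C7, C8 and C8a are spectators. The step needs chemoselectivity for the enol ether over the vinyl and alkyne groups, which the much higher nucleophilicity of the tetrasubstituted silyl enol ether toward an electrophilic carbene secures, and regioselectivity, which is fixed because quaternary C7 allows only the C6=C4a enol ether. The neutral carbene source avoids base-induced isomerisation of the skipped enyne, and quaternary C7 keeps the product from aromatising.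

Step 8
Reactants: 12 (4S,5R,6S)-5,6-bis(TBSO)-2-chloro-4-ethenyl-6-methyl-3-(prop-2-yn-1-yl)cyclohex-2-en-1-one
Product: 14 (1S,5S,6R)-5,6-bis(TBSO)-3-chloro-5-methyl-4-oxo-2-(prop-2-yn-1-yl)cyclohex-2-ene-1-carbaldehyde, via secondary ozonide 13 (not isolated)
Conditions: O3, CH2Cl2, −78 °C; then PPh3, −78 °C to rt
Reagents that add atoms: ozone, [O-][O+]=O
Why: Chemoselective ozonolysis with reductive work-up: ozone cleaves the monosubstituted vinyl group far faster than the electron-poor tetrasubstituted chloroenone or the alkyne, revealing C1 as the aldehyde on C8a. The aldehyde (drawn as the carbonyl tautomer) is used crude because C8a–H is doubly activated.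

Step 9
Reactants: 14 (1S,5S,6R)-5,6-bis(TBSO)-3-chloro-5-methyl-4-oxo-2-(prop-2-yn-1-yl)cyclohex-2-ene-1-carbaldehyde
Product: 16 (7S,8R)-7,8-bis(TBSO)-5-chloro-3,7-dimethyl-7,8-dihydro-6H-isochromen-6-one, via exocyclic enol ether 15 (not isolated)
Conditions: Ph3PAuNTf2 (5 mol %), CH2Cl2, rt; then PPTS (10 mol %), rt
Reagents that add atoms: none
Why: Gold-catalysed carbonyl–alkyne cycloisomerisation: the C1 carbonyl (or enol) oxygen adds 6-exo-dig to the activated alkyne at its internal carbon C3, protodeauration gives the exocyclic enol ether 15, and acid moves the double bond into the ring to give the conjugated 4-ylidene-4H-pyran. The C6 carbonyl cannot compete because C6 and C4 are trans across C5=C4a.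

Step 10
Reactants: 17 bromoacetyl bromide; 18 2-(trimethylsilyl)ethanol
Product: 19 2-(trimethylsilyl)ethyl bromoacetate
Conditions: pyridine, CH2Cl2, 0 °C
Reagents that add atoms: none
Why: Acylation of the alcohol by the acid bromide (esterification) with pyridine as acid scavenger; the alkyl bromide is untouched at 0 °C.

Step 11
Reactants: 20 (4R)-4-benzyl-3-propanoyl-1,3-oxazolidin-2-one; 19 2-(trimethylsilyl)ethyl bromoacetate
Product: 21 TMSE (3S)-4-[(4R)-4-benzyl-2-oxo-1,3-oxazolidin-3-yl]-3-methyl-4-oxobutanoate
Conditions: NaN(SiMe3)2, THF, −78 °C; then 19, −78 to −40 °C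
Reagents that add atoms: none
Why: Evans alkylation: the chelated Z sodium enolate is alkylated on the face opposite the benzyl group, which sets the future C5′ centre as S; the (R)-auxiliary is chosen for this sense.

Step 12
Reactants: 21 TMSE (3S)-4-[(4R)-4-benzyl-2-oxo-1,3-oxazolidin-3-yl]-3-methyl-4-oxobutanoate
Product: 22 TMSE (3S)-4-(ethylsulfanyl)-3-methyl-4-oxobutanoate
Conditions: EtSH, n-BuLi, THF, 0 °C
Reagents that add atoms: ethanethiol, CCS
Why: The lithium thiolate displaces the oxazolidinone at the exocyclic carbonyl (auxiliary cleavage to the thioester) without touching the ester or the α-centre.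

Step 13
Reactants: 22 TMSE (3S)-4-(ethylsulfanyl)-3-methyl-4-oxobutanoate
Product: 23 TMSE (3S)-3-methyl-4-oxobutanoate
Conditions: Et3SiH, Pd/C (10%), acetone, rt
Reagents that add atoms: none
Why: Fukuyama reduction: the palladium-catalysed silane reduction of the thioester stops at the aldehyde and leaves the ester and the α-stereocentre intact.

Step 14
Reactants: 23 TMSE (3S)-3-methyl-4-oxobutanoate
Product: 24 TMSE (3S,4E)-3,5-dimethyl-6-oxohex-4-enoate
Conditions: Ph3P=C(CH3)CHO, toluene, 90 °C
Reagents that add atoms: 2-(triphenylphosphoranylidene)propanal, CC(C=O)=P(c1ccccc1)(c1ccccc1)c1ccccc1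
Why: Wittig olefination with the stabilised formyl ylide gives the (E)-trisubstituted enal directly; the neutral conditions preserve the adjacent stereocentre.

Step 15
Reactants: 16 (7S,8R)-7,8-bis(TBSO)-5-chloro-3,7-dimethyl-7,8-dihydro-6H-isochromen-6-one; 24 TMSE (3S,4E)-3,5-dimethyl-6-oxohex-4-enoate
Product: 27 TMSE (3S,4E,6E)-7-[(7S,8R)-7,8-bis(TBSO)-5-chloro-7-methyl-6-oxo-7,8-dihydro-6H-isochromen-3-yl]-3,5-dimethylhepta-4,6-dienoate, via aldol adduct 25 (not isolated), via allylic mesylate 26 (not isolated)
Conditions: LiN(SiMe3)2, THF, −78 °C; 24, −78 °C; then MeSO2Cl, Et3N, −78 to 0 °C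
Reagents that add atoms: none
Why: Vinylogous aldol condensation: the C3 methyl group is vinylogous to the C6 ketone through C3=C4 and C4a=C5, so the amide base gives the extended enolate, which adds through its terminal carbon to the aldehyde, as known for 2-methyl-4-pyranones and 2-methyl-4-ylidene-4H-pyrans. Mesylation and amine-induced elimination then give the conjugated (1′E) alkene; no excess base meets the enal, so C5′ is not endangered.

Step 16
Reactants: 27 TMSE (3S,4E,6E)-7-[(7S,8R)-7,8-bis(TBSO)-5-chloro-7-methyl-6-oxo-7,8-dihydro-6H-isochromen-3-yl]-3,5-dimethylhepta-4,6-dienoate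
Product: 28 (3S,4E,6E)-7-[(7S,8R)-7,8-bis(TBSO)-5-chloro-7-methyl-6-oxo-7,8-dihydro-6H-isochromen-3-yl]-3,5-dimethylhepta-4,6-dienoic acid
Conditions: (Me2N)3S+ Me3SiF2− (TASF), DMF, 0 °C
Reagents that add atoms: none
Why: Fluoride attacks the trimethylsilyl group of the ester and fragmentation releases ethene and the carboxylate (β-silylethyl ester cleavage). At 0 °C the hindered C7 and C8 silyl ethers should be retained, and any loss is harmless because the next step removes them.

Step 17
Reactants: 28 (3S,4E,6E)-7-[(7S,8R)-7,8-bis(TBSO)-5-chloro-7-methyl-6-oxo-7,8-dihydro-6H-isochromen-3-yl]-3,5-dimethylhepta-4,6-dienoic acid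
Product: 29 (3S,4E,6E)-7-[(7S,8R)-5-chloro-7,8-dihydroxy-7-methyl-6-oxo-7,8-dihydro-6H-isochromen-3-yl]-3,5-dimethylhepta-4,6-dienoic acid
Conditions: HF·pyridine, pyridine, THF, 0 °C to rt
Reagents that add atoms: none
Why: Acidic fluoride cleaves both silyl ethers without forming a C8 alkoxide, so retro-aldol opening and epimerisation are avoided. C7 (S), C8 (R) and C5′ (S) are those set in steps 2 and 11.

## Compound list

1 | 2-methylcyclopentane-1,3-dione | CC1C(=O)CCC1=O | starting material
2 | 2-hydroxy-2-methylcyclopentane-1,3-dione | CC1(O)C(=O)CCC1=O | intermediate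
3 | (2S,3R)-2,3-dihydroxy-2-methylcyclopentan-1-one (hydroxyls trans) | O=C1[C@@](C)(O)[C@H](O)CC1 | intermediate
4 | (2S,3R)-2,3-bis(tert-butyldimethylsilyloxy)-2-methylcyclopentan-1-one | O=C1[C@@](C)(O[Si](C)(C)C(C)(C)C)[C@H](O[Si](C)(C)C(C)(C)C)CC1 | intermediate
5 | (4R,5S)-4,5-bis(TBSO)-5-methyl-1-(trimethylsilyloxy)cyclopent-1-ene (not isolated) | C[Si](C)(C)OC1=CC[C@@H](O[Si](C)(C)C(C)(C)C)[C@]1(C)O[Si](C)(C)C(C)(C)C | intermediate
6 | (4R,5S)-4,5-bis(TBSO)-5-methylcyclopent-2-en-1-one | O=C1[C@@](C)(O[Si](C)(C)C(C)(C)C)[C@H](O[Si](C)(C)C(C)(C)C)C=C1 | intermediate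
7 | propargyl bromide (3-bromoprop-1-yne) | C#CCBr | starting material
8 | lithium (3S,4R,5S)-4,5-bis(TBSO)-3-ethenyl-5-methylcyclopent-1-en-1-olate (not isolated) | [Li+].[O-]C1=C[C@H](C=C)[C@@H](O[Si](C)(C)C(C)(C)C)[C@]1(C)O[Si](C)(C)C(C)(C)C | intermediate
9 | (2S,3S,4R,5S)-4,5-bis(TBSO)-3-ethenyl-5-methyl-2-(prop-2-yn-1-yl)cyclopentan-1-one | C#CC[C@@H]1C(=O)[C@@](C)(O[Si](C)(C)C(C)(C)C)[C@H](O[Si](C)(C)C(C)(C)C)[C@H]1C=C | intermediate
10 | (3S,4R,5S)-4,5-bis(TBSO)-3-ethenyl-5-methyl-2-(prop-2-yn-1-yl)-1-(trimethylsilyloxy)cyclopent-1-ene | C#CCC1=C(O[Si](C)(C)C)[C@@](C)(O[Si](C)(C)C(C)(C)C)[C@H](O[Si](C)(C)C(C)(C)C)[C@H]1C=C | intermediate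
11 | 6,6-dichloro-2,3-bis(TBSO)-4-ethenyl-2-methyl-5-(prop-2-yn-1-yl)-1-(trimethylsilyloxy)bicyclo[3.1.0]hexane, ring centres as in 10, CCl2 bridge on the face opposite the vinyl group (not isolated) | C#CC[C@]12[C@H](C=C)[C@@H](O[Si](C)(C)C(C)(C)C)[C@](C)(O[Si](C)(C)C(C)(C)C)[C@@]1(O[Si](C)(C)C)C2(Cl)Cl | intermediate
12 | (4S,5R,6S)-5,6-bis(TBSO)-2-chloro-4-ethenyl-6-methyl-3-(prop-2-yn-1-yl)cyclohex-2-en-1-one | C#CCC1=C(Cl)C(=O)[C@@](C)(O[Si](C)(C)C(C)(C)C)[C@H](O[Si](C)(C)C(C)(C)C)[C@H]1C=C | intermediate
13 | (4S,5R,6S)-5,6-bis(TBSO)-2-chloro-6-methyl-3-(prop-2-yn-1-yl)-4-(1,2,4-trioxolan-3-yl)cyclohex-2-en-1-one, both epimers at the trioxolane carbon (not isolated) | C#CCC1=C(Cl)C(=O)[C@@](C)(O[Si](C)(C)C(C)(C)C)[C@H](O[Si](C)(C)C(C)(C)C)[C@H]1C2OCOO2 | intermediate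
14 | (1S,5S,6R)-5,6-bis(TBSO)-3-chloro-5-methyl-4-oxo-2-(prop-2-yn-1-yl)cyclohex-2-ene-1-carbaldehyde | C#CCC1=C(Cl)C(=O)[C@@](C)(O[Si](C)(C)C(C)(C)C)[C@H](O[Si](C)(C)C(C)(C)C)[C@H]1C=O | intermediate
15 | (7S,8R)-7,8-bis(TBSO)-5-chloro-7-methyl-3-methylidene-3,4,7,8-tetrahydro-6H-isochromen-6-one (not isolated) | C=C1CC2=C(Cl)C(=O)[C@@](C)(O[Si](C)(C)C(C)(C)C)[C@H](O[Si](C)(C)C(C)(C)C)C2=CO1 | intermediate
16 | (7S,8R)-7,8-bis(TBSO)-5-chloro-3,7-dimethyl-7,8-dihydro-6H-isochromen-6-one | CC1=CC2=C(Cl)C(=O)[C@@](C)(O[Si](C)(C)C(C)(C)C)[C@H](O[Si](C)(C)C(C)(C)C)C2=CO1 | intermediate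
17 | bromoacetyl bromide | BrCC(Br)=O | starting material
18 | 2-(trimethylsilyl)ethanol | C[Si](C)(C)CCO | starting material
19 | 2-(trimethylsilyl)ethyl bromoacetate | C[Si](C)(C)CCOC(=O)CBr | intermediate
20 | (4R)-4-benzyl-3-propanoyl-1,3-oxazolidin-2-one | CCC(=O)N1[C@H](Cc2ccccc2)COC1=O | starting material
21 | 2-(trimethylsilyl)ethyl (3S)-4-[(4R)-4-benzyl-2-oxo-1,3-oxazolidin-3-yl]-3-methyl-4-oxobutanoate | C[Si](C)(C)CCOC(=O)C[C@H](C)C(=O)N1[C@H](Cc2ccccc2)COC1=O | intermediate
22 | 2-(trimethylsilyl)ethyl (3S)-4-(ethylsulfanyl)-3-methyl-4-oxobutanoate | CCSC(=O)[C@@H](C)CC(=O)OCC[Si](C)(C)C | intermediate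
23 | 2-(trimethylsilyl)ethyl (3S)-3-methyl-4-oxobutanoate | O=C[C@@H](C)CC(=O)OCC[Si](C)(C)C | intermediate
24 | 2-(trimethylsilyl)ethyl (3S,4E)-3,5-dimethyl-6-oxohex-4-enoate | O=C/C(C)=C/[C@@H](C)CC(=O)OCC[Si](C)(C)C | intermediate
25 | 2-(trimethylsilyl)ethyl (3S,4E)-7-[(7S,8R)-7,8-bis(TBSO)-5-chloro-7-methyl-6-oxo-7,8-dihydro-6H-isochromen-3-yl]-6-hydroxy-3,5-dimethylhept-4-enoate, both C6 epimers (not isolated) | C[Si](C)(C)CCOC(=O)C[C@H](C)/C=C(\C)C(O)CC1=CC2=C(Cl)C(=O)[C@@](C)(O[Si](C)(C)C(C)(C)C)[C@H](O[Si](C)(C)C(C)(C)C)C2=CO1 | intermediate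
26 | 6-methanesulfonate of 25, both C6 epimers (not isolated) | C[Si](C)(C)CCOC(=O)C[C@H](C)/C=C(\C)C(OS(C)(=O)=O)CC1=CC2=C(Cl)C(=O)[C@@](C)(O[Si](C)(C)C(C)(C)C)[C@H](O[Si](C)(C)C(C)(C)C)C2=CO1 | intermediate
27 | 2-(trimethylsilyl)ethyl (3S,4E,6E)-7-[(7S,8R)-7,8-bis(TBSO)-5-chloro-7-methyl-6-oxo-7,8-dihydro-6H-isochromen-3-yl]-3,5-dimethylhepta-4,6-dienoate | CC(/C=C/C1=CC2=C(Cl)C(=O)[C@@](C)(O[Si](C)(C)C(C)(C)C)[C@H](O[Si](C)(C)C(C)(C)C)C2=CO1)=C\[C@@H](C)CC(=O)OCC[Si](C)(C)C | intermediate
28 | (3S,4E,6E)-7-[(7S,8R)-7,8-bis(TBSO)-5-chloro-7-methyl-6-oxo-7,8-dihydro-6H-isochromen-3-yl]-3,5-dimethylhepta-4,6-dienoic acid | CC(/C=C/C1=CC2=C(Cl)C(=O)[C@@](C)(O[Si](C)(C)C(C)(C)C)[C@H](O[Si](C)(C)C(C)(C)C)C2=CO1)=C\[C@@H](C)CC(=O)O | intermediate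
29 | (3S,4E,6E)-7-[(7S,8R)-5-chloro-7,8-dihydroxy-7-methyl-6-oxo-7,8-dihydro-6H-isochromen-3-yl]-3,5-dimethylhepta-4,6-dienoic acid | CC(/C=C/C1=CC2=C(Cl)C(=O)[C@@](C)(O)[C@H](O)C2=CO1)=C\[C@@H](C)CC(=O)O | target

## Step count and least certain steps

Total step count: 17. Longest linear sequence: 12 steps (steps 1–9 and 15–17, from 1). The side-chain branch is 5 steps (steps 10–14).

**Step 7 (key step).** The most likely failures are competing cyclopropanation of the vinyl group, hydrolytic loss of the crowded tetrasubstituted enol ether before the carbene is captured, or thermal isomerisation of the skipped enyne. The fallback forms the same two bonds with an unchlorinated carbon and adds chlorine afterwards. It sets out from 10. Simmons–Smith cyclopropanation (Et2Zn, CH2I2) would give the siloxycyclopropane 2,3-bis(TBSO)-4-ethenyl-2-methyl-5-(prop-2-yn-1-yl)-1-(trimethylsilyloxy)bicyclo[3.1.0]hexane F1. Oxidative ring expansion with FeCl3 in DMF followed by NaOAc, through the β-keto radical and the β-chloro ketone, would give the enone (4S,5R,6S)-5,6-bis(TBSO)-4-ethenyl-6-methyl-3-(prop-2-yn-1-yl)cyclohex-2-en-1-one F2. Nucleophilic epoxidation (t-BuOOH, DBU), which touches only the enone, would give the epoxy ketone, the 2,3-epoxide of F2, F3. Opening with HCl in ether at the α-carbon C5 and loss of the tertiary β-hydroxyl would return the route at 12.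

**Step 2.** The enzyme may show insufficient diastereo- or enantioselectivity on this small polar dione, or the 2-hydroxy-1,3-dione may ring-open hydrolytically in buffer. The fallback sets out from 2. Hydroxyl-directed reduction with Me4NBH(OAc)3 delivers hydride intramolecularly from the face of the C7 hydroxyl and should give the racemic trans-diol rac-(2S*,3R*)-2,3-dihydroxy-2-methylcyclopentan-1-one F4. Lipase-catalysed acylation with vinyl acetate would resolve it; the (3R) alcohol is expected to react, giving (1R,2S)-2-hydroxy-2-methyl-3-oxocyclopentyl acetate F5, which is separated from the unreacted enantiomer. Lipase-mediated hydrolysis of the acetate returns the route at 3.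

**Step 5.** C-alkylation of the copper-bound enolate may be slow, so that protonation or SN2′ attack giving allenyl products takes over. The fallback separates the two events. It sets out from 6: the same cuprate addition in the presence of Me3SiCl would give the silyl enol ether (3S,4R,5S)-4,5-bis(TBSO)-3-ethenyl-5-methyl-1-(trimethylsilyloxy)cyclopent-1-ene F6, which is purified. MeLi then regenerates the copper-free lithium enolate 8, which is alkylated with 7 in THF/HMPA. The route is rejoined at 9.

**Step 9.** The doubly activated aldehyde 14 may lose the C8 silyloxy group by β-elimination before the ring closes, or the terminal alkyne may divert the gold catalyst. The fallback forms O2–C3 by carbonyl condensation instead of alkyne hydroalkoxylation. It sets out from 12. Hydration of the alkyne with HgSO4 in dilute H2SO4 and aqueous acetone (alkene oxymercuration is reversible under these conditions) would give the methyl ketone (4S,5R,6S)-5,6-bis(TBSO)-2-chloro-4-ethenyl-6-methyl-3-(2-oxopropyl)cyclohex-2-en-1-one F7. Ozonolysis of its vinyl group would give the keto-aldehyde (1S,5S,6R)-5,6-bis(TBSO)-3-chloro-5-methyl-4-oxo-2-(2-oxopropyl)cyclohex-2-ene-1-carbaldehyde F8. Acid-catalysed cyclodehydration of this 1,5-dicarbonyl compound (PPTS) returns the route at 16.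

**Step 15.** The amide base or the enolate may add at C1, the elimination may be incomplete or unselective, or γ-deprotonation of the enal may erode C5′. The fallback makes the C–C bond under Lewis-acidic conditions. It sets out from 16. Silylation with TBSOTf and Et3N would give the silyl trienol ether (7S,8R)-6,7,8-tris(TBSO)-5-chloro-7-methyl-3-methylidene-7,8-dihydro-3H-isochromene F9. A vinylogous Mukaiyama aldol addition of its exocyclic methylene carbon to 24 (BF3·OEt2, CH2Cl2, −78 °C) would give the aldol adduct 25, now isolated. Dehydration under neutral conditions with the Burgess reagent rejoins the route at 27.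

## Further compounds

F1 | step 7 | 2,3-bis(TBSO)-4-ethenyl-2-methyl-5-(prop-2-yn-1-yl)-1-(trimethylsilyloxy)bicyclo[3.1.0]hexane, ring centres as in 10, methylene bridge opposite the vinyl group | C#CC[C@]12[C@H](C=C)[C@@H](O[Si](C)(C)C(C)(C)C)[C@](C)(O[Si](C)(C)C(C)(C)C)[C@@]1(O[Si](C)(C)C)C2
F2 | step 7 | (4S,5R,6S)-5,6-bis(TBSO)-4-ethenyl-6-methyl-3-(prop-2-yn-1-yl)cyclohex-2-en-1-one | C#CCC1=CC(=O)[C@@](C)(O[Si](C)(C)C(C)(C)C)[C@H](O[Si](C)(C)C(C)(C)C)[C@H]1C=C
F3 | step 7 | 2,3-epoxide of F2 (both epoxide faces, other centres as in F2) | C#CCC12OC1C(=O)[C@@](C)(O[Si](C)(C)C(C)(C)C)[C@H](O[Si](C)(C)C(C)(C)C)[C@H]2C=C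
F4 | step 2 | rac-(2S*,3R*)-2,3-dihydroxy-2-methylcyclopentan-1-one (racemic trans-diol) | O=C1[C@@](C)(O)[C@H](O)CC1.O=C1[C@](C)(O)[C@@H](O)CC1
F5 | step 2 | (1R,2S)-2-hydroxy-2-methyl-3-oxocyclopentyl acetate | O=C1[C@@](C)(O)[C@H](OC(C)=O)CC1
F6 | step 5 | (3S,4R,5S)-4,5-bis(TBSO)-3-ethenyl-5-methyl-1-(trimethylsilyloxy)cyclopent-1-ene | C[Si](C)(C)OC1=C[C@H](C=C)[C@@H](O[Si](C)(C)C(C)(C)C)[C@]1(C)O[Si](C)(C)C(C)(C)C
F7 | step 9 | (4S,5R,6S)-5,6-bis(TBSO)-2-chloro-4-ethenyl-6-methyl-3-(2-oxopropyl)cyclohex-2-en-1-one | CC(=O)CC1=C(Cl)C(=O)[C@@](C)(O[Si](C)(C)C(C)(C)C)[C@H](O[Si](C)(C)C(C)(C)C)[C@H]1C=C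
F8 | step 9 | (1S,5S,6R)-5,6-bis(TBSO)-3-chloro-5-methyl-4-oxo-2-(2-oxopropyl)cyclohex-2-ene-1-carbaldehyde | CC(=O)CC1=C(Cl)C(=O)[C@@](C)(O[Si](C)(C)C(C)(C)C)[C@H](O[Si](C)(C)C(C)(C)C)[C@H]1C=O
F9 | step 15 | (7S,8R)-6,7,8-tris(TBSO)-5-chloro-7-methyl-3-methylidene-7,8-dihydro-3H-isochromene | C=C1C=C2C(Cl)=C(O[Si](C)(C)C(C)(C)C)[C@@](C)(O[Si](C)(C)C(C)(C)C)[C@H](O[Si](C)(C)C(C)(C)C)C2=CO1
A1 | alternative 1 | 2-(trimethylsilyl)ethyl (3S,4E,6E)-7-[4-(1-chloro-2,3-dioxobutylidene)-5-formyl-4H-pyran-2-yl]-3,5-dimethylhepta-4,6-dienoate | CC(/C=C/C1=C/C(=C(\Cl)C(=O)C(C)=O)C(C=O)=CO1)=C\[C@@H](C)CC(=O)OCC[Si](C)(C)C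
A2 | alternative 1 | 2-(trimethylsilyl)ethyl (3S,4E,6E)-7-[(7S)-5-chloro-7-hydroxy-7-methyl-6,8-dioxo-7,8-dihydro-6H-isochromen-3-yl]-3,5-dimethylhepta-4,6-dienoate | CC(/C=C/C1=CC2=C(Cl)C(=O)[C@@](C)(O)C(=O)C2=CO1)=C\[C@@H](C)CC(=O)OCC[Si](C)(C)C
A3 | alternative 2 | (5R,6S)-5,6-bis(TBSO)-2-chloro-4-[(dimethylamino)methylidene]-3,6-dimethylcyclohex-2-en-1-one | CC1=C(Cl)C(=O)[C@@](C)(O[Si](C)(C)C(C)(C)C)[C@H](O[Si](C)(C)C(C)(C)C)C1=CN(C)C
A4 | alternative 2 | 2-(trimethylsilyl)ethyl (3S,4E,6E)-8-chloro-3,5-dimethyl-8-oxoocta-4,6-dienoate | O=C(Cl)/C=C/C(C)=C/[C@@H](C)CC(=O)OCC[Si](C)(C)C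
A5 | alternative 2 | 2-(trimethylsilyl)ethyl (3S,4E,6E)-7-[(7S,8R)-7,8-bis(TBSO)-5-chloro-7-methyl-6-oxo-7,8-dihydro-6H-isochromen-3-yl]-3,5-dimethylhepta-4,6-dienoate (identical with 27) | CC(/C=C/C1=CC2=C(Cl)C(=O)[C@@](C)(O[Si](C)(C)C(C)(C)C)[C@H](O[Si](C)(C)C(C)(C)C)C2=CO1)=C\[C@@H](C)CC(=O)OCC[Si](C)(C)C
A6 | alternative 3 | 2-(trimethylsilyl)ethyl (3S,4E,6E)-7-{4-[(3S)-1-chloro-3-methyl-2,4-dioxo-3-(triethylsilyloxy)butylidene]-5-(trifluoromethanesulfonyloxy)-4H-pyran-2-yl}-3,5-dimethylhepta-4,6-dienoate | CC(/C=C/C1=C/C(=C(\Cl)C(=O)[C@@](C)(O[Si](CC)(CC)CC)C=O)C(OS(=O)(=O)C(F)(F)F)=CO1)=C\[C@@H](C)CC(=O)OCC[Si](C)(C)C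
A7 | alternative 3 | 2-(trimethylsilyl)ethyl (3S,4E,6E)-7-[(7S,8R)-5-chloro-8-hydroxy-7-methyl-6-oxo-7-(triethylsilyloxy)-7,8-dihydro-6H-isochromen-3-yl]-3,5-dimethylhepta-4,6-dienoate | CC(/C=C/C1=CC2=C(Cl)C(=O)[C@@](C)(O[Si](CC)(CC)CC)[C@H](O)C2=CO1)=C\[C@@H](C)CC(=O)OCC[Si](C)(C)C
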